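**Strategy.** Andavadoic acid is cut across its 1,2-dioxolane ring (O1–O2–C3–C4–C5) at C4–C5 and O2–C3. C5, its methyl, the 10-phenyldecyl chain and both oxygens come from a methyl-ketone-level silylperoxy ketal; C3, C4, the C3 methyl and the acetate arm come from methyl 3-methylbut-3-enoate, a 1,1-disubstituted alkene. One Lewis-acid operation turns the ketal into a peroxycarbenium ion, joins it to the alkene CH2 and closes the peroxide ring, creating both quaternary stereocentres. The precursor is the triethylsilylperoxy methyl ketal of 12-phenyldodecan-2-one, reached without concentrated hydrogen peroxide by ozonolysis of a 2-methyl-1-alkene in methanol. The racemic trans ester is then resolved and saponified.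

Key step: step 6

Remark: ring atoms are numbered O1–O2–C3–C4–C5 as in the name of the target; in the (3R,5S) target the two ring methyl groups are trans. The annulation product is a racemate (its SMILES shows one enantiomer). Its cis-dimethyl C3 epimer, also racemic, is removed by chromatography within the key step. The enantiomer separation is counted as a step.

**Route**

Step 1
Reactants: 1 8-bromooct-1-ene; 2 2-phenylethylmagnesium chloride
Product: 3 10-phenyldec-1-ene
Conditions: Li2CuCl4 (3 mol%), THF–NMP, 0 °C → rt
Reagents that add atoms: none
Why: Copper-catalysed sp3–sp3 cross-coupling of a primary alkyl Grignard reagent with an unhindered primary bromide (Kochi coupling) is fast at 0 °C and leaves the terminal alkene untouched.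

Step 2
Reactants: 3 10-phenyldec-1-ene; 4 2-bromopropene
Product: 6 2-methyl-12-phenyldodec-1-ene, via B-(10-phenyldecyl)-9-BBN 5 (not isolated)
Conditions: 9-BBN, THF, rt; then 2-bromopropene (1.5 equiv), PdCl2(dppf) (3 mol%), 3 M aq. K3PO4, THF–DMF, 50 °C (sealed)
Reagents that add atoms: none
Why: Anti-Markovnikov hydroboration of the monosubstituted alkene with 9-BBN followed by B-alkyl Suzuki–Miyaura coupling with the vinylic bromide installs the isopropenyl end without alkene migration.

Step 3
Reactants: 6 2-methyl-12-phenyldodec-1-ene
Product: 9 racemic 2-hydroperoxy-2-methoxy-12-phenyldodecane, via primary ozonide 7 (not isolated), via carbonyl oxide 8 (not isolated)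
Conditions: O3/O2, CH2Cl2–MeOH (4:1), −78 °C, Sudan Red 7B end-point; N2 purge; concentrate below 25 °C (no reductant)
Reagents that add atoms: ozone, [O-][O+]=O; methanol, CO
Why: In this ozonolysis by the Criegee mechanism the primary ozonide of a 1,1-disubstituted alkene should cyclorevert mainly to formaldehyde and the more substituted ketone O-oxide, which methanol traps as the α-methoxy hydroperoxide, while the alkylbenzene ring reacts far more slowly with ozone than the alkene and the new ketal centre is racemic and later destroyed.

Step 4
Reactants: 9 racemic 2-hydroperoxy-2-methoxy-12-phenyldodecane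
Product: 10 racemic triethyl[(2-methoxy-12-phenyldodecan-2-yl)peroxy]silane
Conditions: Et3SiCl, imidazole, DMF, 0 °C; chromatography on Et3N-deactivated silica
Reagents that add atoms: chlorotriethylsilane, CC[Si](Cl)(CC)CC
Why: O-Silylation of the terminal hydroperoxy oxygen under imidazole buffering is ordinary silyl-ether formation, and the basic medium protects the acid-labile peroxyketal.

Step 5
Reactants: 11 3-methylbut-3-enoic acid
Product: 12 methyl 3-methylbut-3-enoate
Conditions: MeI, KHCO3, DMF, rt; pentane extraction, distillation
Reagents that add atoms: iodomethane, CI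
Why: SN2 O-alkylation of the carboxylate with iodomethane uses a base too weak to move the β,γ double bond into conjugation.

Step 6
Reactants: 10 racemic triethyl[(2-methoxy-12-phenyldodecan-2-yl)peroxy]silane; 12 methyl 3-methylbut-3-enoate
Product: 15 racemic methyl 2-[(3R*,5S*)-3,5-dimethyl-5-(10-phenyldecyl)-1,2-dioxolan-3-yl]acetate, via peroxycarbenium ion 13 (not isolated), via tertiary carbocation 14 (not isolated)
Conditions: SnCl4 (1.2 equiv), 12 (2.5 equiv), CH2Cl2, −78 °C; H2O quench; SiO2 chromatography (C3 epimer removed)
Reagents that add atoms: none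
Why: SnCl4 removes methoxide from 10 to give the dialkyl-stabilised peroxycarbenium ion 13, the CH2 terminus of 12 adds to it (C4–C5) to leave tertiary carbocation 14 at C3, and the silylated peroxy oxygen captures that cation (O2–C3) while chloride takes the triethylsilyl group. The closest known reaction type is the Lewis-acid (3+2) annulation of silylperoxy ketals with 1,1-disubstituted alkenes via peroxycarbenium ions, applied here to an alkene that carries an ester one CH2 away. The 1,2-dioxolane closes by a five-membered cation–oxygen collapse onto a planar tertiary carbocation, a closure that breaks no π bond and so meets no endo-trig restriction. C5 arises from the planar peroxycarbenium ion and C3 from the planar carbocation with no controlling element at either, so the trans-dimethyl pair (3R*,5S*) and its C3 epimer should both form as racemates and are parted on silica. The selectivity needed is regiochemical and chemoselective: bond formation at the alkene CH2 is secured by the 1,1-disubstitution (tertiary rather than primary cation), ionisation of OMe rather than OOSi by the higher Lewis basicity of the ether oxygen, and ring closure rather than ester participation by the fact that the ester carbonyl could only close a four-membered ring.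

Step 7
Reactants: 15 racemic methyl 2-[(3R*,5S*)-3,5-dimethyl-5-(10-phenyldecyl)-1,2-dioxolan-3-yl]acetate
Product: 16 methyl 2-[(3R,5S)-3,5-dimethyl-5-(10-phenyldecyl)-1,2-dioxolan-3-yl]acetate
Conditions: preparative chiral HPLC or SFC, amylose tris(3,5-dimethylphenylcarbamate) phase, hexane–i-PrOH; the wanted fraction is to be identified by the sign of optical rotation of the acid derived from it, compared with the natural product
Reagents that add atoms: none
Why: This is a physical resolution by preparative enantioselective chromatography in which the phenyl ring and the ester supply the contacts for the polysaccharide carbamate phase, and no bond at C3 or C5 is made or broken.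

Step 8
Reactants: 16 methyl 2-[(3R,5S)-3,5-dimethyl-5-(10-phenyldecyl)-1,2-dioxolan-3-yl]acetate
Product: 17 andavadoic acid, 2-[(3R,5S)-3,5-dimethyl-5-(10-phenyldecyl)-1,2-dioxolan-3-yl]acetic acid
Conditions: LiOH·H2O, THF–H2O (3:1), 0 °C → rt; then 1 M HCl to pH 3
Reagents that add atoms: lithium hydroxide, [Li+].[OH-]
Why: In this BAc2 saponification of an unhindered methyl ester neither peroxy carbon carries a hydrogen, so Kornblum–DeLaMare fragmentation is impossible, and the carboxylate resists α-deprotonation, so C3 should not epimerise by retro-oxa-Michael opening.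

**Compound list**

1 | 8-bromooct-1-ene | C=CCCCCCCBr | starting material
2 | 2-phenylethylmagnesium chloride | Cl[Mg]CCc1ccccc1 | starting material
3 | 10-phenyldec-1-ene | C=CCCCCCCCCc1ccccc1 | intermediate
4 | 2-bromopropene | C=C(C)Br | starting material
5 | 9-(10-phenyldecyl)-9-borabicyclo[3.3.1]nonane | c1ccccc1CCCCCCCCCCB2C3CCCC2CCC3 | intermediate (not isolated)
6 | 2-methyl-12-phenyldodec-1-ene | C=C(C)CCCCCCCCCCc1ccccc1 | intermediate
7 | 4-methyl-4-(10-phenyldecyl)-1,2,3-trioxolane (primary ozonide, racemic) | CC1(CCCCCCCCCCc2ccccc2)COOO1 | intermediate (not isolated)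
8 | 12-phenyldodecan-2-one O-oxide (carbonyl oxide) | CC(CCCCCCCCCCc1ccccc1)=[O+][O-] | intermediate (not isolated)
9 | 2-hydroperoxy-2-methoxy-12-phenyldodecane (racemic) | CC(OC)(OO)CCCCCCCCCCc1ccccc1 | intermediate
10 | triethyl[(2-methoxy-12-phenyldodecan-2-yl)peroxy]silane (racemic) | CC(OC)(OO[Si](CC)(CC)CC)CCCCCCCCCCc1ccccc1 | intermediate
11 | 3-methylbut-3-enoic acid | C=C(C)CC(=O)O | starting material
12 | methyl 3-methylbut-3-enoate | C=C(C)CC(=O)OC | intermediate
13 | 12-phenyl-2-[(triethylsilyl)peroxy]dodecan-2-ylium (peroxycarbenium ion) | C[C+](OO[Si](CC)(CC)CC)CCCCCCCCCCc1ccccc1 | intermediate (not isolated)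
14 | 1-methoxy-3,5-dimethyl-1-oxo-15-phenyl-5-[(triethylsilyl)peroxy]pentadecan-3-ylium (tertiary carbocation, racemic) | COC(=O)C[C+](C)CC(C)(OO[Si](CC)(CC)CC)CCCCCCCCCCc1ccccc1 | intermediate (not isolated)
15 | methyl 2-[(3R*,5S*)-3,5-dimethyl-5-(10-phenyldecyl)-1,2-dioxolan-3-yl]acetate (racemate, ring methyls trans; one enantiomer drawn) | C[C@]1(CCCCCCCCCCc2ccccc2)C[C@](C)(CC(=O)OC)OO1 | intermediate
16 | methyl 2-[(3R,5S)-3,5-dimethyl-5-(10-phenyldecyl)-1,2-dioxolan-3-yl]acetate (single enantiomer) | C[C@]1(CCCCCCCCCCc2ccccc2)C[C@](C)(CC(=O)OC)OO1 | intermediate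
17 | andavadoic acid, 2-[(3R,5S)-3,5-dimethyl-5-(10-phenyldecyl)-1,2-dioxolan-3-yl]acetic acid | C[C@]1(CCCCCCCCCCc2ccccc2)C[C@](C)(CC(=O)O)OO1 | target

**Step count and risk**

Total step count: 8 (seven transformations and one chromatographic resolution).
Longest linear sequence: 7 (steps 1, 2, 3, 4, 6, 7, 8); step 5 is a one-step side branch.

Steps most likely to fail:

1. Step 6. The ester may bind the Lewis acid and lower the nucleophilicity of the alkene. The peroxycarbenium ion could then decay by O–O heterolysis and alkyl migration, or the C3 cation could lose a proton to open-chain unsaturated peroxides faster than the ring closes. The fallback sets out from 10 and comes back at 15, forming the two bonds in separate, known operations. Mukaiyama-type addition of 2-(trimethylsilyloxy)propene to the peroxycarbenium ion of 10 (cat. TMSOTf, CH2Cl2, −78 °C) should give racemic 4-methyl-14-phenyl-4-[(triethylsilyl)peroxy]tetradecan-2-one F1. Acidic methanol (cat. HCl, MeOH, 0 °C → rt) should remove the silyl group and close the β-hydroperoxy ketone to the cyclic peroxyketal 3-methoxy-3,5-dimethyl-5-(10-phenyldecyl)-1,2-dioxolane F2. TiCl4-mediated substitution at C3 with 1-methoxy-1-(trimethylsilyloxy)ethene (CH2Cl2, −78 °C), through the 1,2-dioxolan-3-yl cation, should then give 15 with its C3 epimer, and the route continues with the same chromatographic separation.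

2. Step 7. Enantiorecognition may be too weak at preparative loading, because the two quaternary centres differ only in methyl against a flexible chain, and the peaks may overlap. The fallback sets out from 15 and comes back at 17, replacing the physical resolution by covalent diastereomers. Saponification of 15 (LiOH, THF–H2O) gives racemic 2-[(3R*,5S*)-3,5-dimethyl-5-(10-phenyldecyl)-1,2-dioxolan-3-yl]acetic acid F3. DCC/DMAP N-acylation of (4S)-4-benzyl-1,3-oxazolidin-2-one with F3 gives two diastereomeric imides to be separated on ordinary silica. The wanted one is (4S)-4-benzyl-3-{2-[(3R,5S)-3,5-dimethyl-5-(10-phenyldecyl)-1,2-dioxolan-3-yl]acetyl}-1,3-oxazolidin-2-one F4. Cleavage with LiOH/H2O2 (THF–H2O, 0 °C), to which the dialkyl peroxide is inert, releases 17 directly.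

3. Step 3. The primary ozonide may partition towards the ketone and formaldehyde O-oxide, prolonged ozone exposure may attack the arene, or the α-methoxy hydroperoxide may revert to the ketone on concentration or on silica. The fallback sets out from 6 and comes back at 9. Ozonolysis with reductive work-up (O3, CH2Cl2, −78 °C; Me2S) converges all material on 12-phenyldodecan-2-one F5. Ketalisation (HC(OMe)3, MeOH, cat. TsOH) gives 2,2-dimethoxy-12-phenyldodecane F6. Acid-catalysed exchange of one methoxy group with a slight excess of ethereal hydrogen peroxide (perhydrolysis of the ketal, behind a shield) returns 9.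

**Further compounds**

F1 | step 6 | 4-methyl-14-phenyl-4-[(triethylsilyl)peroxy]tetradecan-2-one (racemic) | CC(=O)CC(C)(OO[Si](CC)(CC)CC)CCCCCCCCCCc1ccccc1
F2 | step 6 | 3-methoxy-3,5-dimethyl-5-(10-phenyldecyl)-1,2-dioxolane (racemic mixture of diastereomers) | COC1(C)CC(C)(CCCCCCCCCCc2ccccc2)OO1
F3 | step 7 | 2-[(3R*,5S*)-3,5-dimethyl-5-(10-phenyldecyl)-1,2-dioxolan-3-yl]acetic acid (racemate, one enantiomer drawn) | C[C@]1(CCCCCCCCCCc2ccccc2)C[C@](C)(CC(=O)O)OO1
F4 | step 7 | (4S)-4-benzyl-3-{2-[(3R,5S)-3,5-dimethyl-5-(10-phenyldecyl)-1,2-dioxolan-3-yl]acetyl}-1,3-oxazolidin-2-one | C[C@]1(CCCCCCCCCCc2ccccc2)C[C@](C)(CC(=O)N2C(=O)OC[C@@H]2Cc3ccccc3)OO1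
F5 | step 3 | 12-phenyldodecan-2-one | CC(=O)CCCCCCCCCCc1ccccc1
F6 | step 3 | 2,2-dimethoxy-12-phenyldodecane | CC(OC)(OC)CCCCCCCCCCc1ccccc1
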